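**Retrosynthetic overview**
1. Jaspaquinol (18) ⇐ quinone 17 ⇐ dimethyl ether 16; the hydroquinone is unmasked last under mild conditions, and the ring methyl comes from enol triflate 15 by iron-catalysed coupling with MeMgBr.
2. 15 ⇐ 2,2-dimethylcyclopentanone (10) + gem-dibromide 9 in one flask, by a β-oxido carbenoid one-carbon ring enlargement: the cyclohexene ring is made from the cyclopentane of 10, and the inserted ring atom is the former aldehyde carbon of the chain.
3. Enabling feature: in alkoxide 12 and carbenoid 13, cyclopentane C1 carries the oxido group and the exocyclic carbenoid carbon and lies between quaternary C2 (gem-dimethyl) and C5H2. The alkoxide on C1 and the Li/Br carbenoid on the exocyclic carbon make the C1–C2 bond migrate, so the new ring atom lands between C1 and CMe2 and the enolate C=C sits where the tetrasubstituted alkene is needed.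
4. 9 ⇐ trisnor aldehyde 7 ⇐ terminal epoxide 6 ⇐ farnesylarene 4 ⇐ 1,4-dimethoxybenzene (1) + (2E,6E)-farnesyl bromide (2).
5. Ring order: the arene and the cyclopentane are bought; the six-membered carbocycle is the only ring formed (step 7); both (E)-alkenes are carried over from 2.

Key step: step 7

Assumption: commercial farnesyl bromide is taken as the pure (2E,6E) isomer; 5, 6, 12 and 13 are stereoisomer mixtures at centres that are erased in steps 4 and 7, so no stereocontrol is needed there.

**Step 1**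
Reactants: 1 1,4-dimethoxybenzene; 2 (2E,6E)-farnesyl bromide
Product: 4 2-[(2E,6E)-3,7,11-trimethyldodeca-2,6,10-trien-1-yl]-1,4-dimethoxybenzene, via 2,5-dimethoxyphenyllithium 3 (not isolated)
Conditions: n-BuLi, TMEDA, THF, 0 °C; then 2, −78 °C → rt
Reagents that add atoms: none
Why: Methoxy-directed ortho-lithiation followed by SN2 alkylation of the aryllithium at the primary allylic bromide should give the linear product with both (E)-alkenes untouched; no stereocentre is formed.

**Step 2**
Reactants: 4 2-[(2E,6E)-3,7,11-trimethyldodeca-2,6,10-trien-1-yl]-1,4-dimethoxybenzene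
Product: 5 (6E,10E)-3-bromo-12-(2,5-dimethoxyphenyl)-2,6,10-trimethyldodeca-6,10-dien-2-ol (racemic)
Conditions: NBS, THF/H2O, 0 °C
Reagents that add atoms: N-bromosuccinimide, O=C1CCC(=O)N1Br; water, O
Why: Terminal-selective bromohydrin formation of a polyprenyl chain should occur at the most exposed trisubstituted alkene, with water opening the bromonium ion at the tertiary carbon; the new stereocentre is racemic and is removed in step 4.

**Step 3**
Reactants: 5 (6E,10E)-3-bromo-12-(2,5-dimethoxyphenyl)-2,6,10-trimethyldodeca-6,10-dien-2-ol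
Product: 6 2-[(2E,6E)-9-(3,3-dimethyloxiran-2-yl)-3,7-dimethylnona-2,6-dien-1-yl]-1,4-dimethoxybenzene (racemic)
Conditions: K2CO3, MeOH, rt
Reagents that add atoms: none
Why: Intramolecular Williamson displacement of bromide by the tertiary alkoxide should close the epoxide; the racemic centre is kept until step 4.

**Step 4**
Reactants: 6 2-[(2E,6E)-9-(3,3-dimethyloxiran-2-yl)-3,7-dimethylnona-2,6-dien-1-yl]-1,4-dimethoxybenzene
Product: 7 (4E,8E)-10-(2,5-dimethoxyphenyl)-4,8-dimethyldeca-4,8-dienal
Conditions: H5IO6, THF/Et2O, 0 °C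
Reagents that add atoms: none
Why: Periodic acid should hydrolyse the epoxide (water entering at the tertiary carbon, so the aldehyde keeps the epoxide oxygen) and cleave the glycol in one pot, removing the stereocentre and leaving the internal alkenes intact.

**Step 5**
Reactants: 7 (4E,8E)-10-(2,5-dimethoxyphenyl)-4,8-dimethyldeca-4,8-dienal
Product: 8 (4E,8E)-10-(2,5-dimethoxyphenyl)-4,8-dimethyldeca-4,8-dienal hydrazone (C=N geometry of no consequence)
Conditions: N2H4·H2O (excess), EtOH, 0 °C → rt
Reagents that add atoms: hydrazine, NN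
Why: Condensation of an unhindered aldehyde with excess hydrazine should give the N-unsubstituted hydrazone, the excess suppressing azine formation.

**Step 6**
Reactants: 8 (4E,8E)-10-(2,5-dimethoxyphenyl)-4,8-dimethyldeca-4,8-dienal hydrazone
Product: 9 2-[(2E,6E)-10,10-dibromo-3,7-dimethyldeca-2,6-dien-1-yl]-1,4-dimethoxybenzene
Conditions: CuBr2, LiOt-Bu, THF, 0 °C → rt
Reagents that add atoms: CuBr2, Br[Cu]Br
Why: Oxidation of the hydrazone by CuBr2 to the diazoalkane and its bromination with loss of N2 (hydrazone to gem-dibromide conversion) is non-acidic and should leave the alkenes and the arene untouched.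

**Step 7**
Reactants: 9 2-[(2E,6E)-10,10-dibromo-3,7-dimethyldeca-2,6-dien-1-yl]-1,4-dimethoxybenzene; 10 2,2-dimethylcyclopentan-1-one
Product: 15 2-[(3E,7E)-9-(2,5-dimethoxyphenyl)-3,7-dimethylnona-3,7-dien-1-yl]-3,3-dimethylcyclohex-1-en-1-yl trifluoromethanesulfonate, via lithium carbenoid 11 (not isolated), via lithium alkoxide 12 (not isolated), via β-oxido carbenoid 13 (not isolated), via lithium enolate 14 (not isolated)
Conditions: lithium 2,2,6,6-tetramethylpiperidide, THF/Et2O, −105 °C; then 10, −105 → −78 °C; then n-BuLi (1.1 equiv), −95 → −20 °C; then Comins' reagent, −78 °C → rt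
Reagents that add atoms: Comins' reagent, N-(5-chloropyridin-2-yl)bis(trifluoromethanesulfonyl)imide, Clc1ccc(N(S(=O)(=O)C(F)(F)F)S(=O)(=O)C(F)(F)F)nc1
Why: The hindered lithium amide deprotonates gem-dibromide 9 at very low temperature to (1,1-dibromoalkyl)lithium 11, which adds 1,2 to ketone 10 to give alkoxide 12; the hindered amine set free is lithiated only slowly at this temperature, so n-BuLi then exchanges one bromine of 12 for lithium and gives β-oxido carbenoid 13. On warming, loss of LiBr from 13 is concerted with a 1,2-shift of the C1–C2 ring bond to the carbenoid carbon, which inserts that carbon into the ring and leaves lithium enolate 14 with its C=C between the old carbonyl carbon and the inserted carbon, and O-sulfonylation by Comins' reagent then gives 15. The closest known reaction type is the β-oxido carbenoid ring enlargement of cycloalkanone–(1,1-dibromoalkyl)lithium adducts, followed by standard O-triflation of a lithium enolate. No ring is closed by cyclisation: the six-membered ring arises from the five-membered one by a one-carbon ring expansion (1,2-alkyl shift), and the stereocentres of 12 and 13 are destroyed, so nothing stereochemical has to be controlled. The selectivity needed is migration of quaternary C2 in preference to C5H2 and to a hydride shift from the chain CH2; the higher migratory aptitude of the more substituted, more electron-rich carbon toward the electrophilic carbenoid, the push of the alkoxide on C1, and relief of the congestion between the carbenoid carbon and the gem-dimethyl group all favour C2. Because the enolate is formed regiospecifically and is trapped without equilibration, the triflate, and hence the tetrasubstituted alkene of the target, can only lie between the chain-bearing carbon and the carbon that will take the methyl group.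

**Step 8**
Reactants: 15 2-[(3E,7E)-9-(2,5-dimethoxyphenyl)-3,7-dimethylnona-3,7-dien-1-yl]-3,3-dimethylcyclohex-1-en-1-yl trifluoromethanesulfonate
Product: 16 2-[(2E,6E)-3,7-dimethyl-9-(2,6,6-trimethylcyclohex-1-en-1-yl)nona-2,6-dien-1-yl]-1,4-dimethoxybenzene
Conditions: MeMgBr, Fe(acac)3 (cat.), THF/NMP, −30 → 0 °C
Reagents that add atoms: methylmagnesium bromide, C[Mg]Br
Why: Iron-catalysed Kumada-type cross-coupling of an alkenyl triflate with a methyl Grignard reagent should replace the triflate by methyl with the alkene position fixed; aryl ethers and isolated alkenes are inert.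

**Step 9**
Reactants: 16 2-[(2E,6E)-3,7-dimethyl-9-(2,6,6-trimethylcyclohex-1-en-1-yl)nona-2,6-dien-1-yl]-1,4-dimethoxybenzene
Product: 17 2-[(2E,6E)-3,7-dimethyl-9-(2,6,6-trimethylcyclohex-1-en-1-yl)nona-2,6-dien-1-yl]cyclohexa-2,5-diene-1,4-dione
Conditions: (NH4)2Ce(NO3)6, MeCN/H2O, 0 °C
Reagents that add atoms: water, O
Why: Oxidative demethylation of a hydroquinone dimethyl ether by tetravalent cerium (arene radical cation, attack of water, loss of methanol) should give the quinone, and brief exposure at 0 °C in aqueous acetonitrile should be too mild to cyclise the polyene.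

**Step 10**
Reactants: 17 2-[(2E,6E)-3,7-dimethyl-9-(2,6,6-trimethylcyclohex-1-en-1-yl)nona-2,6-dien-1-yl]cyclohexa-2,5-diene-1,4-dione
Product: 18 jaspaquinol, 2-[(2E,6E)-3,7-dimethyl-9-(2,6,6-trimethylcyclohex-1-en-1-yl)nona-2,6-dien-1-yl]benzene-1,4-diol
Conditions: Na2S2O4, Et2O/H2O, rt, under argon
Reagents that add atoms: none
Why: Dithionite reduction of a benzoquinone to the hydroquinone is mild and neutral, so the alkenes should not migrate and chroman formation should not occur.

**Compound list**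
1 | 1,4-dimethoxybenzene | COc1ccc(OC)cc1 | starting material
2 | (2E,6E)-farnesyl bromide | CC(C)=CCC/C(C)=C/CC/C(C)=C/CBr | starting material
3 | 2,5-dimethoxyphenyllithium | [Li]c1cc(OC)ccc1OC | intermediate
4 | 2-[(2E,6E)-3,7,11-trimethyldodeca-2,6,10-trien-1-yl]-1,4-dimethoxybenzene | CC(C)=CCC/C(C)=C/CC/C(C)=C/Cc1cc(OC)ccc1OC | intermediate
5 | (6E,10E)-3-bromo-12-(2,5-dimethoxyphenyl)-2,6,10-trimethyldodeca-6,10-dien-2-ol (racemic) | CC(C)(O)C(Br)CC/C(C)=C/CC/C(C)=C/Cc1cc(OC)ccc1OC | intermediate
6 | 2-[(2E,6E)-9-(3,3-dimethyloxiran-2-yl)-3,7-dimethylnona-2,6-dien-1-yl]-1,4-dimethoxybenzene (racemic) | CC1(C)OC1CC/C(C)=C/CC/C(C)=C/Cc2cc(OC)ccc2OC | intermediate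
7 | (4E,8E)-10-(2,5-dimethoxyphenyl)-4,8-dimethyldeca-4,8-dienal | O=CCC/C(C)=C/CC/C(C)=C/Cc1cc(OC)ccc1OC | intermediate
8 | (4E,8E)-10-(2,5-dimethoxyphenyl)-4,8-dimethyldeca-4,8-dienal hydrazone | NN=CCC/C(C)=C/CC/C(C)=C/Cc1cc(OC)ccc1OC | intermediate
9 | 2-[(2E,6E)-10,10-dibromo-3,7-dimethyldeca-2,6-dien-1-yl]-1,4-dimethoxybenzene | BrC(Br)CC/C(C)=C/CC/C(C)=C/Cc1cc(OC)ccc1OC | intermediate
10 | 2,2-dimethylcyclopentan-1-one | CC1(C)CCCC1=O | starting material
11 | [(4E,8E)-1,1-dibromo-10-(2,5-dimethoxyphenyl)-4,8-dimethyldeca-4,8-dien-1-yl]lithium | [Li]C(Br)(Br)CC/C(C)=C/CC/C(C)=C/Cc1cc(OC)ccc1OC | intermediate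
12 | lithium 1-[(4E,8E)-1,1-dibromo-10-(2,5-dimethoxyphenyl)-4,8-dimethyldeca-4,8-dien-1-yl]-2,2-dimethylcyclopentan-1-olate (racemic) | [Li]OC1(C(Br)(Br)CC/C(C)=C/CC/C(C)=C/Cc2cc(OC)ccc2OC)CCCC1(C)C | intermediate
13 | lithium 1-[(4E,8E)-1-bromo-10-(2,5-dimethoxyphenyl)-1-lithio-4,8-dimethyldeca-4,8-dien-1-yl]-2,2-dimethylcyclopentan-1-olate (β-oxido carbenoid, diastereomer mixture) | [Li]OC1(C([Li])(Br)CC/C(C)=C/CC/C(C)=C/Cc2cc(OC)ccc2OC)CCCC1(C)C | intermediate
14 | lithium 2-[(3E,7E)-9-(2,5-dimethoxyphenyl)-3,7-dimethylnona-3,7-dien-1-yl]-3,3-dimethylcyclohex-1-en-1-olate | [Li]OC1=C(CC/C(C)=C/CC/C(C)=C/Cc2cc(OC)ccc2OC)C(C)(C)CCC1 | intermediate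
15 | 2-[(3E,7E)-9-(2,5-dimethoxyphenyl)-3,7-dimethylnona-3,7-dien-1-yl]-3,3-dimethylcyclohex-1-en-1-yl trifluoromethanesulfonate | O=S(=O)(OC1=C(CC/C(C)=C/CC/C(C)=C/Cc2cc(OC)ccc2OC)C(C)(C)CCC1)C(F)(F)F | intermediate
16 | 2-[(2E,6E)-3,7-dimethyl-9-(2,6,6-trimethylcyclohex-1-en-1-yl)nona-2,6-dien-1-yl]-1,4-dimethoxybenzene | CC1=C(CC/C(C)=C/CC/C(C)=C/Cc2cc(OC)ccc2OC)C(C)(C)CCC1 | intermediate
17 | 2-[(2E,6E)-3,7-dimethyl-9-(2,6,6-trimethylcyclohex-1-en-1-yl)nona-2,6-dien-1-yl]cyclohexa-2,5-diene-1,4-dione | CC1=C(CC/C(C)=C/CC/C(C)=C/CC2=CC(=O)C=CC2=O)C(C)(C)CCC1 | intermediate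
18 | jaspaquinol | CC1=C(CC/C(C)=C/CC/C(C)=C/Cc2cc(O)ccc2O)C(C)(C)CCC1 | target

**Step count and risks**
Total step count: 10. Longest linear sequence: 10 steps (from 1 and 2 to 18); ketone 10 enters at step 7.

Step 7 (most at risk). The (1,1-dibromoalkyl)lithium may collapse by α- or β-elimination or deprotonate ketone 10 at C5 faster than it adds to the hindered carbonyl. In the rearrangement, the 1,2-shift of the quaternary ring carbon may be outrun by migration of the ring methylene or by a hydride shift from the chain methylene. The hindered enolate may also be butylated by the 1-bromobutane formed before it is triflated. The fallback reverses the roles of the fragments: the chain is attached by sp2–sp3 cross-coupling to a ring made by a homologation in which methylene migration is the wanted event. It sets out from 10 and 7 and returns at 16. For the ring part, 10 with diazoethane and catalytic Sc(OTf)3 (toluene, −78 °C) should insert CHMe on the methylene side, enlarging the cyclopentanone to 2,2,6-trimethylcyclohexan-1-one F1, which has a single enolisable position. Tf2O with 2,6-di-tert-butyl-4-methylpyridine would then give 2,6,6-trimethylcyclohex-1-en-1-yl trifluoromethanesulfonate F2. For the chain part, Pinnick oxidation of 7 (NaClO2, NaH2PO4, 2-methyl-2-butene) would give (4E,8E)-10-(2,5-dimethoxyphenyl)-4,8-dimethyldeca-4,8-dienoic acid F3. N-Hydroxypyridine-2-thione and DCC would convert it into the Barton ester 2-thioxopyridin-1(2H)-yl (4E,8E)-10-(2,5-dimethoxyphenyl)-4,8-dimethyldeca-4,8-dienoate F4. Irradiation with CHI3 (Barton decarboxylative iodination) would give the one-carbon-shorter iodide 2-[(2E,6E)-9-iodo-3,7-dimethylnona-2,6-dien-1-yl]-1,4-dimethoxybenzene F5. Zinc insertion (Zn, LiCl, THF) would give [(3E,7E)-9-(2,5-dimethoxyphenyl)-3,7-dimethylnona-3,7-dien-1-yl]zinc iodide F6, and Negishi coupling of F6 with F2 (Pd(OAc)2, SPhos, THF/NMP) would give 16.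

Step 6. Oxidation of the hydrazone may stall at azine formation, the diazoalkane may lose nitrogen with a 1,2-hydride shift instead of taking up two bromines, or CuBr2 may brominate the electron-rich arene. The fallback does without the gem-dibromide and reaches the same enolate from a sulfinyl-stabilised chlorocarbenoid precursor. It sets out from 7 and returns at 15. Aldehyde 7 would be reduced (NaBH4, MeOH) to (4E,8E)-10-(2,5-dimethoxyphenyl)-4,8-dimethyldeca-4,8-dien-1-ol F7. Di-p-tolyl disulfide and PBu3 would convert F7 into the sulfide 2-[(2E,6E)-3,7-dimethyl-10-(4-methylphenylsulfanyl)deca-2,6-dien-1-yl]-1,4-dimethoxybenzene F8. Oxidation (NaIO4, MeOH/H2O) would give the sulfoxide 2-[(2E,6E)-3,7-dimethyl-10-(4-methylphenylsulfinyl)deca-2,6-dien-1-yl]-1,4-dimethoxybenzene F9. Chlorination (NCS, K2CO3, CH2Cl2) would give 2-[(2E,6E)-10-chloro-3,7-dimethyl-10-(4-methylphenylsulfinyl)deca-2,6-dien-1-yl]-1,4-dimethoxybenzene F10 as a diastereomer mixture. LiN(i-Pr)2 in THF at −78 °C would give the thermally stable lithiated chloro sulfoxide F11, which can be given time to add to 10 and form the lithium alkoxide adduct F12. t-BuLi would then effect sulfoxide–lithium exchange to the dilithio β-oxido chlorocarbenoid F13, which should lose LiCl and rearrange as in step 7 to enolate 14; trapping with Comins' reagent returns 15.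

Step 8. The Grignard reagent may attack sulfur of the hindered triflate (S–O cleavage back to the enolate), or reduction may compete with C–C coupling. The fallback uses a leaving group that cannot be cleaved in this way and a palladium-catalysed methyl transfer from aluminium. It sets out from 9 and 10 and returns at 16. Step 7 would be run as far as enolate 14, which would be trapped with diethyl chlorophosphate to give the enol phosphate diethyl 2-[(3E,7E)-9-(2,5-dimethoxyphenyl)-3,7-dimethylnona-3,7-dien-1-yl]-3,3-dimethylcyclohex-1-en-1-yl phosphate F14. F14 would be methylated with AlMe3 and catalytic Pd(PPh3)4 in ClCH2CH2Cl to give 16.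

**Further compounds**
F1 | step 7 | 2,2,6-trimethylcyclohexan-1-one (racemic) | CC1CCCC(C)(C)C1=O
F2 | step 7 | 2,6,6-trimethylcyclohex-1-en-1-yl trifluoromethanesulfonate | CC1=C(OS(=O)(=O)C(F)(F)F)C(C)(C)CCC1
F3 | step 7 | (4E,8E)-10-(2,5-dimethoxyphenyl)-4,8-dimethyldeca-4,8-dienoic acid | OC(=O)CC/C(C)=C/CC/C(C)=C/Cc1cc(OC)ccc1OC
F4 | step 7 | 2-thioxopyridin-1(2H)-yl (4E,8E)-10-(2,5-dimethoxyphenyl)-4,8-dimethyldeca-4,8-dienoate | S=C1C=CC=CN1OC(=O)CC/C(C)=C/CC/C(C)=C/Cc2cc(OC)ccc2OC
F5 | step 7 | 2-[(2E,6E)-9-iodo-3,7-dimethylnona-2,6-dien-1-yl]-1,4-dimethoxybenzene | ICC/C(C)=C/CC/C(C)=C/Cc1cc(OC)ccc1OC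
F6 | step 7 | [(3E,7E)-9-(2,5-dimethoxyphenyl)-3,7-dimethylnona-3,7-dien-1-yl]zinc iodide | I[Zn]CC/C(C)=C/CC/C(C)=C/Cc1cc(OC)ccc1OC
F7 | step 6 | (4E,8E)-10-(2,5-dimethoxyphenyl)-4,8-dimethyldeca-4,8-dien-1-ol | OCCC/C(C)=C/CC/C(C)=C/Cc1cc(OC)ccc1OC
F8 | step 6 | 2-[(2E,6E)-3,7-dimethyl-10-(4-methylphenylsulfanyl)deca-2,6-dien-1-yl]-1,4-dimethoxybenzene | Cc1ccc(SCCC/C(C)=C/CC/C(C)=C/Cc2cc(OC)ccc2OC)cc1
F9 | step 6 | 2-[(2E,6E)-3,7-dimethyl-10-(4-methylphenylsulfinyl)deca-2,6-dien-1-yl]-1,4-dimethoxybenzene | Cc1ccc(S(=O)CCC/C(C)=C/CC/C(C)=C/Cc2cc(OC)ccc2OC)cc1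
F10 | step 6 | 2-[(2E,6E)-10-chloro-3,7-dimethyl-10-(4-methylphenylsulfinyl)deca-2,6-dien-1-yl]-1,4-dimethoxybenzene | Cc1ccc(S(=O)C(Cl)CC/C(C)=C/CC/C(C)=C/Cc2cc(OC)ccc2OC)cc1
F11 | step 6 | lithiated chloro sulfoxide derived from F10 | Cc1ccc(S(=O)C([Li])(Cl)CC/C(C)=C/CC/C(C)=C/Cc2cc(OC)ccc2OC)cc1
F12 | step 6 | lithium alkoxide adduct of F11 and 10 | Cc1ccc(S(=O)C(Cl)(CC/C(C)=C/CC/C(C)=C/Cc2cc(OC)ccc2OC)C2(O[Li])CCCC2(C)C)cc1
F13 | step 6 | dilithio β-oxido chlorocarbenoid | [Li]OC1(C([Li])(Cl)CC/C(C)=C/CC/C(C)=C/Cc2cc(OC)ccc2OC)CCCC1(C)C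
F14 | step 8 | diethyl 2-[(3E,7E)-9-(2,5-dimethoxyphenyl)-3,7-dimethylnona-3,7-dien-1-yl]-3,3-dimethylcyclohex-1-en-1-yl phosphate | CCOP(=O)(OCC)OC1=C(CC/C(C)=C/CC/C(C)=C/Cc2cc(OC)ccc2OC)C(C)(C)CCC1
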